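At early times the delta run makes product at 0.0126 M h⁻¹ and the gamma run at 0.0269 M h⁻¹, so 4.00 times the substrate buys a factor of only 2.13. The quick number asked for starts there.

the same everywhere: free catalyst 0.20 mM
- delta: substrate 0.050 M; coupling partner 0.50 M; run made earlier
- gamma: substrate 0.20 M; coupling partner 0.50 M; run made earlier
- flask: substrate 0.10 M; coupling partner 0.500 M

| run | time / h | product / % | substrate / % |
|---|---|---|---|
| delta | 0.333 | 8.2 | 91.0 |
| delta | 0.500 | 12.6 | 86.7 |
| delta | 0.833 | 20.9 | 79.1 |
| delta | 1.33 | 31.0 | 68.8 |
| delta | 2.50 | 49.8 | 49.9 |
| delta | 4.00 | 65.5 | 34.7 |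
| gamma | 0.250 | 3.4 | 96.9 |
| gamma | 0.833 | 11.2 | 89.0 |
| gamma | 1.33 | 17.2 | 82.7 |
| gamma | 2.00 | 25.0 | 74.6 |
| gamma | 3.00 | 35.4 | 64.3 |
| gamma | 4.00 | 44.6 | 55.4 |

(readings scatter by 0.3 percentage points)

- factor on the rate of making product when 50% of the substrate are converted if coupling partner is charged twice over
- factor on the rate when 50% of the substrate are converted if free catalyst is charged at 2.0 mM instead

- no earlier run changes the charge of free catalyst; that part of a forecast is a guess
- no earlier run changes the charge of coupling partner; that part of a forecast is a guess

If rate follows [substrate] at the dilute end and ignores it at the crowded end, a plain join is V[substrate]/(K + [substrate]). The two early rates read K as 0.122 M and V as 0.0432 M h⁻¹. Late in each run the rate lies below this law, at 0.0196 M h⁻¹ in gamma and 0.00523 M h⁻¹ in delta. Read as lost catalyst, the shortfall is 0.0591 h⁻¹ in gamma and 0.0839 h⁻¹ in delta. Gamma makes product faster than delta yet reads a smaller loss per hour, so the loss is taken here to run by the clock, not by the turnover. The mean of the two, 0.0715 h⁻¹, gives the catalyst life, the hours in which working catalyst falls by a factor e: 14.0 h.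

In the flask the law puts 50% conversion at 3.11 h, shorter than that life. If rate goes with the catalyst charged, which no earlier run tests, the same conversion with 2.0 mM of free catalyst comes sooner by the ratio of charges, so less catalyst is lost on the way, and the reckoning here gives a factor of 12.2. The forecast gives 9, lower than this, and 1.6 for doubled coupling partner, and says “Catalyst death could mimic this, but I can't separate the two.” Neither run changes [coupling partner], so that factor gets no reckoning here.

The simulation gives 0.781 for doubled coupling partner and 13.4 for the larger catalyst charge.

    substrate + free catalyst ⇌ catalyst intermediate A (K = 34.4 M⁻¹, k = 2.51 M⁻¹ s⁻¹)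
    coupling partner + catalyst intermediate A → catalyst intermediate B (k = 0.683 M⁻¹ s⁻¹)
    catalyst intermediate B → free catalyst + product (k = 0.0656 s⁻¹)
    coupling partner + free catalyst ⇌ idle complex, settled at all times (K = 4.70 M⁻¹)
    free catalyst → spent catalyst (k = 1.58 × 10⁻⁴ s⁻¹)

The flask reaches 50% conversion at 3.21 h, against a catalyst life of 14.0 h, which predicts 20.5% lost, and it then holds 26.8% of its catalyst as spent catalyst. In the flask with 2.0 mM, if that time shortens by the ratio of charges, the life predicts 2.27% lost, and at the same conversion spent catalyst stands at 2.68%.

The data come from a simulation on assumed constants; the scatter is artificial.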